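**Retrosynthetic overview**
- The target is reached by BCl3 dealkylation (5-OMe and 6'-O-iPr) of 6'-isopropoxy-5,6,7,2',3',4'-hexamethoxyflavone. That flavone is cut at O1–C8a and C4–C4a (3,4,5-trimethoxybenzyne plus an arylpropiolic acid) and at O1–C2 (pyranone closure).
- The strategy rests on ring A: O1 on C8a and the C4 carbonyl carbon on C4a are ortho neighbours, with C5–OMe beside C4a and C8–H beside C8a. This is the footprint of an acyloxy group added across the aryne bond of 3,4,5-trimethoxybenzyne, oxygen on the carbon remote from the flanking OMe and acyl on the carbon next to it.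
- Ring B (C1' between 2'-OMe and 6'-O, then 3'- and 4'-OMe) has the same 1-oxy-3,4,5-trimethoxy array. Both aryl rings therefore come from 3,4,5-trimethoxyphenol through one bromophenol, which is turned into the silyl triflate on one side and into the aldehyde, dibromoolefin and propiolic acid on the other.
- Ring order: rings A and B are bought as the same phenol; ring C is the only ring built and closes last, in the aryne step.

Key step: step 9

Remark: the target has no stereocentre and no configurationally stable axis, so no stereochemical operation is needed and the route compounds carry no stereodescriptors. Flavone numbering is O1, C2 (aryl-bearing), C3, C4 (C=O), C4a, C5–C8, C8a.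

**Route**

Step 1
Reactants: 1 3,4,5-trimethoxyphenol
Product: 2 2-bromo-3,4,5-trimethoxyphenol
Conditions: NBS (1.0 equiv), CH2Cl2, −78 °C to 0 °C
Reagents that add atoms: N-bromosuccinimide, O=C1CCC(=O)N1Br
Why: Electrophilic aromatic bromination at one of the two equivalent free positions (C2/C6), where one equivalent of NBS at low temperature should stop at the monobromide.

Step 2
Reactants: 2 2-bromo-3,4,5-trimethoxyphenol
Product: 3 (2-bromo-3,4,5-trimethoxyphenoxy)trimethylsilane
Conditions: HMDS, THF, reflux; evaporate, use crude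
Reagents that add atoms: hexamethyldisilazane, C[Si](C)(C)N[Si](C)(C)C
Why: O-silylation of the phenol by a silazane gives the aryl silyl ether with ammonia as the only by-product, so the moisture-sensitive ether can be taken on without purification.

Step 3
Reactants: 3 (2-bromo-3,4,5-trimethoxyphenoxy)trimethylsilane
Product: 5 3,4,5-trimethoxy-2-(trimethylsilyl)phenol, via aryllithium 4 (not isolated)
Conditions: n-BuLi (1.1 equiv), THF, −78 °C to rt; sat. aq NH4Cl
Reagents that add atoms: none
Why: Bromine–lithium exchange gives the ortho-lithio aryl silyl ether 4, which should undergo anionic 1,3 O-to-C silyl migration (retro-Brook rearrangement) driven by formation of the lithium phenoxide.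

Step 4
Reactants: 5 3,4,5-trimethoxy-2-(trimethylsilyl)phenol
Product: 6 3,4,5-trimethoxy-2-(trimethylsilyl)phenyl trifluoromethanesulfonate
Conditions: Tf2O (1.2 equiv), pyridine, CH2Cl2, 0 °C
Reagents that add atoms: trifluoromethanesulfonic anhydride, O=S(=O)(OS(=O)(=O)C(F)(F)F)C(F)(F)F
Why: O-sulfonylation of the phenol under amine base gives the ortho-silyl aryl triflate (Kobayashi-type aryne precursor), and the basic medium protects the electron-rich arylsilane from protodesilylation.

Step 5
Reactants: 2 2-bromo-3,4,5-trimethoxyphenol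
Product: 7 2-bromo-1-isopropoxy-3,4,5-trimethoxybenzene
Conditions: 2-bromopropane (2 equiv), K2CO3, DMF, 60 °C
Reagents that add atoms: 2-bromopropane, CC(C)Br
Why: Williamson etherification of the phenoxide installs an isopropyl ether that withstands organolithium and fluoride conditions and masks the future 6'-OH.

Step 6
Reactants: 7 2-bromo-1-isopropoxy-3,4,5-trimethoxybenzene
Product: 9 6-isopropoxy-2,3,4-trimethoxybenzaldehyde, via aryllithium 8 (not isolated)
Conditions: n-BuLi (1.1 equiv), THF, −78 °C; DMF, −78 °C to rt; 1 M HCl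
Reagents that add atoms: N,N-dimethylformamide, CN(C)C=O
Why: Bromine–lithium exchange followed by formylation of the aryllithium with DMF (Bouveault aldehyde synthesis), the tetrahedral adduct collapsing to the aldehyde only on acidic work-up.

Step 7
Reactants: 9 6-isopropoxy-2,3,4-trimethoxybenzaldehyde
Product: 10 2-(2,2-dibromovinyl)-1-isopropoxy-3,4,5-trimethoxybenzene
Conditions: CBr4 (2 equiv), PPh3 (4 equiv), CH2Cl2, 0 °C
Reagents that add atoms: carbon tetrabromide, BrC(Br)(Br)Br
Why: Corey–Fuchs (Ramirez) dibromoolefination, a Wittig reaction of the aldehyde with the ylide Ph3P=CBr2 formed in the flask from CBr4 and PPh3.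

Step 8
Reactants: 10 2-(2,2-dibromovinyl)-1-isopropoxy-3,4,5-trimethoxybenzene
Product: 12 3-(6-isopropoxy-2,3,4-trimethoxyphenyl)propiolic acid, via lithium acetylide 11 (not isolated)
Conditions: n-BuLi (2.2 equiv), THF, −78 °C to 0 °C; CO2 (g), −78 °C; cold 1 M HCl to pH 2–3
Reagents that add atoms: carbon dioxide, O=C=O
Why: Second stage of the Corey–Fuchs sequence, in which bromine–lithium exchange, Fritsch–Buttenberg–Wiechell 1,2-shift and deprotonation give the lithium acetylide 11, which is carboxylated by CO2.

Step 9
Reactants: 6 3,4,5-trimethoxy-2-(trimethylsilyl)phenyl trifluoromethanesulfonate; 12 3-(6-isopropoxy-2,3,4-trimethoxyphenyl)propiolic acid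
Product: 15 2-(6-isopropoxy-2,3,4-trimethoxyphenyl)-5,6,7-trimethoxy-4H-chromen-4-one, via aryne 13 (not isolated), via ynone 14 (not isolated)
Conditions: 6 (1.8 equiv), CsF (5 equiv), THF, sealed tube, 110–125 °C
Reagents that add atoms: none
Why: Fluoride attack at silicon of 6 expels triflate and releases aryne 13 slowly; the caesium carboxylate of 12 adds through oxygen to the aryne carbon next to C–H, and the resulting aryl anion, ortho to the flanking OMe, attacks the neighbouring ester carbonyl through a four-membered tetrahedral alkoxide that opens to the ortho-acyl phenoxide 14, a net insertion of the aryne into the acid C–O bond that forms O1–C8a and C4–C4a. The closest known reaction type is the fluoride-mediated insertion of arynes into carboxylic acids to give ortho-hydroxyaryl ketones, which with arylpropiolic acids runs on to flavones in one pot. Ring C then closes by 6-endo-dig oxa-Michael addition of the phenoxide of 14 to the ynone carbon bearing ring B (O1–C2), followed by protonation at C3; any 14 that survives would be closed by brief K2CO3 treatment in warm acetone. No stereocentre is created. The step needs oxygen on C8a and acyl on C4a, which is secured by the C3 methoxy group of 13: its inductive effect and the distortion of the aryne direct the nucleophile to the remote carbon and stabilise the anion beside it, while the aprotic medium, slow aryne release and excess of 6 favour acyl transfer over protonation to a plain aryl ester. The 6-endo mode is favoured over 5-exo (aurone) closure by the conjugate-addition polarity of the ynone under basic conditions, and the isopropyl ether keeps the ring B oxygen from competing for the aryne or the alkyne.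

Step 10
Reactants: 15 2-(6-isopropoxy-2,3,4-trimethoxyphenyl)-5,6,7-trimethoxy-4H-chromen-4-one
Product: 16 5-hydroxy-2-(6-hydroxy-2,3,4-trimethoxyphenyl)-6,7-dimethoxy-4H-chromen-4-one (5,6'-dihydroxy-6,7,2',3',4'-pentamethoxyflavone)
Conditions: BCl3 (1 M in CH2Cl2, 4 equiv), CH2Cl2, −78 °C to 0 °C; H2O
Reagents that add atoms: none
Why: Lewis-acid ether cleavage in which the secondary isopropyl ether goes much faster than unactivated aryl methyl ethers and, of the methyl ethers, only the peri 5-OMe is activated through a six-membered boron chelate with the C4 carbonyl, so the other five methoxy groups should survive at or below 0 °C.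

**Compound list**
1 | 3,4,5-trimethoxyphenol | COc1cc(O)cc(OC)c1OC | starting material
2 | 2-bromo-3,4,5-trimethoxyphenol | COc1cc(O)c(Br)c(OC)c1OC | intermediate
3 | (2-bromo-3,4,5-trimethoxyphenoxy)trimethylsilane | COc1cc(O[Si](C)(C)C)c(Br)c(OC)c1OC | intermediate
4 | [2-lithio-3,4,5-trimethoxyphenoxy]trimethylsilane (aryllithium) | [Li]c1c(O[Si](C)(C)C)cc(OC)c(OC)c1OC | intermediate
5 | 3,4,5-trimethoxy-2-(trimethylsilyl)phenol | COc1cc(O)c([Si](C)(C)C)c(OC)c1OC | intermediate
6 | 3,4,5-trimethoxy-2-(trimethylsilyl)phenyl trifluoromethanesulfonate | COc1cc(OS(=O)(=O)C(F)(F)F)c([Si](C)(C)C)c(OC)c1OC | intermediate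
7 | 2-bromo-1-isopropoxy-3,4,5-trimethoxybenzene | COc1cc(OC(C)C)c(Br)c(OC)c1OC | intermediate
8 | (6-isopropoxy-2,3,4-trimethoxyphenyl)lithium (aryllithium) | [Li]c1c(OC(C)C)cc(OC)c(OC)c1OC | intermediate
9 | 6-isopropoxy-2,3,4-trimethoxybenzaldehyde | COc1cc(OC(C)C)c(C=O)c(OC)c1OC | intermediate
10 | 2-(2,2-dibromovinyl)-1-isopropoxy-3,4,5-trimethoxybenzene | COc1cc(OC(C)C)c(C=C(Br)Br)c(OC)c1OC | intermediate
11 | lithium (6-isopropoxy-2,3,4-trimethoxyphenyl)acetylide | [Li]C#Cc1c(OC(C)C)cc(OC)c(OC)c1OC | intermediate
12 | 3-(6-isopropoxy-2,3,4-trimethoxyphenyl)propiolic acid | COc1cc(OC(C)C)c(C#CC(=O)O)c(OC)c1OC | intermediate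
13 | 3,4,5-trimethoxybenzyne (1,2-didehydro-3,4,5-trimethoxybenzene) | COC1=C(OC)C(OC)=CC#C1 | intermediate
14 | 1-(2-hydroxy-4,5,6-trimethoxyphenyl)-3-(6-isopropoxy-2,3,4-trimethoxyphenyl)prop-2-yn-1-one | COc1cc(O)c(C(=O)C#Cc2c(OC(C)C)cc(OC)c(OC)c2OC)c(OC)c1OC | intermediate
15 | 2-(6-isopropoxy-2,3,4-trimethoxyphenyl)-5,6,7-trimethoxy-4H-chromen-4-one (6'-isopropoxy-5,6,7,2',3',4'-hexamethoxyflavone) | COc1cc(OC(C)C)c(-c2cc(=O)c3c(OC)c(OC)c(OC)cc3o2)c(OC)c1OC | intermediate
16 | 5-hydroxy-2-(6-hydroxy-2,3,4-trimethoxyphenyl)-6,7-dimethoxy-4H-chromen-4-one (5,6'-dihydroxy-6,7,2',3',4'-pentamethoxyflavone) | COc1cc(O)c(-c2cc(=O)c3c(O)c(OC)c(OC)cc3o2)c(OC)c1OC | target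

**Step count**
Total: 10 steps. Longest linear sequence: 7 steps (steps 1, 5, 6, 7, 8, 9, 10).

**Steps most likely to fail**

Step 9. The aryl anion formed after O-arylation may be protonated before it transfers the acyl group, leaving a simple aryl ester. The propiolic acid may also lose CO2 at the reaction temperature, or the crowded phenoxide may close 5-exo. The fallback sets out from 1 and 9 and comes back at 15, building ring C by chalcone chemistry instead of the aryne. C-acetylation of 1 with AcOH and BF3·OEt2 at 80–90 °C, at the only free position type, should give 1-(2-hydroxy-4,5,6-trimethoxyphenyl)ethanone F1. Claisen–Schmidt condensation of this with aldehyde 9 (KOH, EtOH, rt) should give (E)-1-(2-hydroxy-4,5,6-trimethoxyphenyl)-3-(6-isopropoxy-2,3,4-trimethoxyphenyl)prop-2-en-1-one F2. Oxidative cyclisation with catalytic I2 in DMSO at 120–130 °C should then give flavone 15.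

Step 10. Dealkylation may go too far, at the 6-OMe next to the new 5-O–boron chelate or at the central 3'-OMe of the crowded ring B array. The departing isopropyl cation may also alkylate the very electron-rich ring B. The fallback sets out from 2 and comes back at 16. It carries the ring B oxygen as a benzyl ether, so that it is removed by hydrogenolysis and only one chelation-directed demethylation remains. Benzylation of 2 (BnBr, K2CO3, DMF) should give 1-(benzyloxy)-2-bromo-3,4,5-trimethoxybenzene F3. Bromine–lithium exchange and DMF quench should give 6-(benzyloxy)-2,3,4-trimethoxybenzaldehyde F4. CBr4/PPh3 should give 1-(benzyloxy)-2-(2,2-dibromovinyl)-3,4,5-trimethoxybenzene F5, and n-BuLi then CO2 should give 3-[6-(benzyloxy)-2,3,4-trimethoxyphenyl]propiolic acid F6. Coupling with 6 under the CsF/THF conditions of step 9 should give 2-[6-(benzyloxy)-2,3,4-trimethoxyphenyl]-5,6,7-trimethoxy-4H-chromen-4-one F7. Hydrogenolysis (H2, Pd/C, EtOAc) should give 2-(6-hydroxy-2,3,4-trimethoxyphenyl)-5,6,7-trimethoxy-4H-chromen-4-one F8. AlCl3 in MeCN at rt to 40 °C should then remove only the carbonyl-chelated 5-OMe and give 16.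

Step 3. n-BuLi may attack silicon of the aryl silyl ether instead of bromine, or the crowded aryllithium may be protonated before the O-to-C silyl shift. The electron-rich arylsilane may also protodesilylate during isolation. The fallback sets out from 1 and comes back at 5, using directed ortho-metalation instead of halogen–metal exchange. Isopropyl isocyanate (catalytic Et3N, CH2Cl2) should convert 1 into 3,4,5-trimethoxyphenyl isopropylcarbamate F9. In one flask, TBSOTf/TMEDA in Et2O should silylate nitrogen to give 3,4,5-trimethoxyphenyl N-(tert-butyldimethylsilyl)-N-isopropylcarbamate F10. n-BuLi/TMEDA at −78 °C should lithiate C2, between the carbamate and the 3-OMe group, and TMSCl should trap the anion as 3,4,5-trimethoxy-2-(trimethylsilyl)phenyl N-(tert-butyldimethylsilyl)-N-isopropylcarbamate F11. Aqueous NaHSO4 work-up should remove the N-silyl group and leave 3,4,5-trimethoxy-2-(trimethylsilyl)phenyl isopropylcarbamate F12. DBU and Et2NH in MeCN at 40 °C should then cleave the carbamate under basic conditions, the expelled isopropyl isocyanate being captured by Et2NH, to give phenol 5, which continues with step 4.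

**Further compounds**
F1 | step 9 | 1-(2-hydroxy-4,5,6-trimethoxyphenyl)ethanone | COc1cc(O)c(C(C)=O)c(OC)c1OC
F2 | step 9 | (E)-1-(2-hydroxy-4,5,6-trimethoxyphenyl)-3-(6-isopropoxy-2,3,4-trimethoxyphenyl)prop-2-en-1-one | COc1cc(O)c(C(=O)/C=C/c2c(OC(C)C)cc(OC)c(OC)c2OC)c(OC)c1OC
F3 | step 10 | 1-(benzyloxy)-2-bromo-3,4,5-trimethoxybenzene | COc1cc(OCc2ccccc2)c(Br)c(OC)c1OC
F4 | step 10 | 6-(benzyloxy)-2,3,4-trimethoxybenzaldehyde | COc1cc(OCc2ccccc2)c(C=O)c(OC)c1OC
F5 | step 10 | 1-(benzyloxy)-2-(2,2-dibromovinyl)-3,4,5-trimethoxybenzene | COc1cc(OCc2ccccc2)c(C=C(Br)Br)c(OC)c1OC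
F6 | step 10 | 3-[6-(benzyloxy)-2,3,4-trimethoxyphenyl]propiolic acid | COc1cc(OCc2ccccc2)c(C#CC(=O)O)c(OC)c1OC
F7 | step 10 | 2-[6-(benzyloxy)-2,3,4-trimethoxyphenyl]-5,6,7-trimethoxy-4H-chromen-4-one | COc1cc(OCc2ccccc2)c(-c2cc(=O)c3c(OC)c(OC)c(OC)cc3o2)c(OC)c1OC
F8 | step 10 | 2-(6-hydroxy-2,3,4-trimethoxyphenyl)-5,6,7-trimethoxy-4H-chromen-4-one | COc1cc(O)c(-c2cc(=O)c3c(OC)c(OC)c(OC)cc3o2)c(OC)c1OC
F9 | step 3 | 3,4,5-trimethoxyphenyl isopropylcarbamate | COc1cc(OC(=O)NC(C)C)cc(OC)c1OC
F10 | step 3 | 3,4,5-trimethoxyphenyl N-(tert-butyldimethylsilyl)-N-isopropylcarbamate | COc1cc(OC(=O)N(C(C)C)[Si](C)(C)C(C)(C)C)cc(OC)c1OC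
F11 | step 3 | 3,4,5-trimethoxy-2-(trimethylsilyl)phenyl N-(tert-butyldimethylsilyl)-N-isopropylcarbamate | COc1cc(OC(=O)N(C(C)C)[Si](C)(C)C(C)(C)C)c([Si](C)(C)C)c(OC)c1OC
F12 | step 3 | 3,4,5-trimethoxy-2-(trimethylsilyl)phenyl isopropylcarbamate | COc1cc(OC(=O)NC(C)C)c([Si](C)(C)C)c(OC)c1OC
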